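**Plan**

- Ring numbering: C1 (quaternary; CH3 and the styryl alkene C7=C8), C2H2, C3H2, C4(CH3)=C5H, C6H(coumarinyl). The only ring alkene, C4=C5, and the exocyclic alkene C7=C8 on C1 are both cut as metathesis retrons. This leaves an open-chain triene that already holds the C1–C6 bond, plus 7-methoxy-6-vinylcoumarin.
- The C1–C6 bond of the triene is then cut between two allyl fragments: a coumarinyl-substituted allyl chloride and a (Z)-3,3-disubstituted allylboronate.
- Forward: the salicylaldehyde is brominated, converted to the bromocoumarin, vinylated, and extended by cross metathesis to the cinnamyl-type chloride. The methyl ketone is taken in four steps to the Z-allylboronate.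
- Pd-catalysed allyl–allyl coupling joins the two fragments. In the last step, ring-closing metathesis forms the single carbocycle (C4=C5) and cross metathesis with the vinylcoumarin forms C7=C8 in the same flask.
- Stereochemistry: C1 (R) and C6 (S) are both set in the allyl–allyl coupling, the absolute sense by the chiral diphosphine and the relative sense by the Z geometry of the boronate. The metathesis step touches neither centre and gives the E-alkene under thermodynamic control.

Key step: step 10

Assumption: the allyl–allyl coupling is taken to proceed by a chair-like 3,3'-reductive elimination that is stereospecific in the boronate geometry, and (S)-MeO-furyl-BIPHEP is taken as the ligand enantiomer that gives the (3S) benzylic centre; if the first run shows the opposite absolute sense, the (R)-ligand is used with nothing else changed.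

**Route**

Step 1
Reactants: 1 2-hydroxy-4-methoxybenzaldehyde
Product: 2 5-bromo-2-hydroxy-4-methoxybenzaldehyde
Conditions: Br2 (1.05 equiv), AcOH, rt
Reagents that add atoms: bromine, BrBr
Why: Electrophilic aromatic bromination should go para to the phenol and ortho to the methoxy group, since the other activated position (C3, between the two oxygens) is the hindered one.

Step 2
Reactants: 2 5-bromo-2-hydroxy-4-methoxybenzaldehyde
Product: 4 6-bromo-7-methoxy-2H-chromen-2-one, via E-cinnamate ester 3 (not isolated)
Conditions: Ph3P=CHCO2Et (1.2 equiv), PhNEt2, reflux (ca. 215 °C)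
Reagents that add atoms: ethyl (triphenylphosphoranylidene)acetate, CCOC(=O)C=P(c1ccccc1)(c1ccccc1)c1ccccc1
Why: Wittig olefination with the stabilised ylide gives the cinnamate, which at this temperature should isomerise E to Z and lactonise with loss of ethanol, the standard one-pot coumarin synthesis from salicylaldehydes.

Step 3
Reactants: 4 6-bromo-7-methoxy-2H-chromen-2-one
Product: 5 7-methoxy-6-vinyl-2H-chromen-2-one
Conditions: Bu3SnCH=CH2 (1.2 equiv), Pd(PPh3)4 (5 mol %), toluene, 100 °C
Reagents that add atoms: tributyl(vinyl)stannane, C=C[Sn](CCCC)(CCCC)CCCC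
Why: Stille coupling of the aryl bromide with a vinylstannane runs under neutral conditions that should leave the lactone untouched.

Step 4
Reactants: 5 7-methoxy-6-vinyl-2H-chromen-2-one
Product: 6 6-[(E)-3-chloroprop-1-en-1-yl]-7-methoxy-2H-chromen-2-one
Conditions: (Z)-ClCH2CH=CHCH2Cl (4 equiv), Hoveyda–Grubbs II (3 mol %), CH2Cl2, 40 °C
Reagents that add atoms: (Z)-1,4-dichlorobut-2-ene, ClC/C=C\CCl
Why: Olefin cross metathesis of a styrene with an excess of a symmetrical allylic alkene should give the E-cinnamyl chloride, the coumarin C3=C4 bond being an electron-poor 1,2-disubstituted alkene that does not take part.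

Step 5
Reactants: 7 5-methylhex-5-en-2-one
Product: 10 6-methylhept-6-en-2-yn-1-ol, via enol phosphate 8 (not isolated), via lithium acetylide 9 (not isolated)
Conditions: LDA (1.05 equiv), THF, −78 °C; ClP(O)(OEt)2, −78 °C → rt; LDA (2.3 equiv), −78 °C → rt; (CH2O)n, 0 °C → rt; aq. NH4Cl
Reagents that add atoms: paraformaldehyde (as formaldehyde), C=O; diethyl chlorophosphate, CCOP(=O)(Cl)OCC (its atoms are retained only in intermediate 8)
Why: Kinetic enolisation at the methyl group, O-phosphorylation and double LDA elimination is the established methyl ketone to terminal alkyne sequence, and the lithium acetylide it leaves should add to formaldehyde in the same flask (acetylide hydroxymethylation).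

Step 6
Reactants: 10 6-methylhept-6-en-2-yn-1-ol
Product: 11 (2Z)-3,6-dimethylhepta-2,6-dien-1-ol
Conditions: MeMgBr (5 equiv), Fe(acac)3 (15 mol %), THF, −78 → 0 °C; aq. NH4Cl
Reagents that add atoms: methylmagnesium bromide, C[Mg]Br
Why: Iron-catalysed, alkoxide-directed syn-carbomagnesiation of a propargylic alcohol delivers methyl to the distal alkyne carbon and magnesium to the proximal one on the same side, so protonation should leave the homoallyl chain cis to CH2OH (Z).

Step 7
Reactants: 11 (2Z)-3,6-dimethylhepta-2,6-dien-1-ol
Product: 12 (2Z)-1-chloro-3,6-dimethylhepta-2,6-diene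
Conditions: NCS, Me2S, CH2Cl2, −30 → 0 °C
Reagents that add atoms: N-chlorosuccinimide, O=C1CCC(=O)N1Cl
Why: Chlorination with the Corey–Kim reagent (alkoxysulfonium salt displaced by chloride in an SN2 step) should convert the primary allylic alcohol to the chloride without allylic transposition or loss of alkene geometry.

Step 8
Reactants: 12 (2Z)-1-chloro-3,6-dimethylhepta-2,6-diene
Product: 13 2-[(2Z)-3,6-dimethylhepta-2,6-dien-1-yl]-4,4,5,5-tetramethyl-1,3,2-dioxaborolane
Conditions: B2pin2 (1.1 equiv), Pd2(dba)3 (1 mol %), THF, 60 °C
Reagents that add atoms: bis(pinacolato)diboron, CC1(C)OB(OC1(C)C)B1OC(C)(C)C(C)(C)O1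
Why: Pd-catalysed allylic borylation (Miyaura type) proceeds by a π-allyl–Pd–boryl species that eliminates at the primary terminus, and the 3,3-disubstituted π-allyl is slow to undergo syn/anti exchange, so the Z geometry should be kept.

Step 9
Reactants: 6 6-[(E)-3-chloroprop-1-en-1-yl]-7-methoxy-2H-chromen-2-one; 13 2-[(2Z)-3,6-dimethylhepta-2,6-dien-1-yl]-4,4,5,5-tetramethyl-1,3,2-dioxaborolane
Product: 14 6-[(3S,4R)-4-ethenyl-4,7-dimethylocta-1,7-dien-3-yl]-7-methoxy-2H-chromen-2-one
Conditions: Pd2(dba)3 (2.5 mol %), (S)-MeO-furyl-BIPHEP (6 mol %), CsF (3 equiv), THF/H2O 10:1, 60 °C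
Reagents that add atoms: none
Why: Pd-catalysed enantioselective allyl–allyl cross-coupling (oxidative addition of the chloride, fluoride-assisted transmetalation, 3,3'-reductive elimination from a bis(η1-allyl)Pd diphosphine complex) joins the two substituted allyl termini; the ligand should fix the face of the aryl-bearing carbon (3S), and the chair-like array with aryl equatorial and the Z-placed homoallyl chain axial should fix the quaternary carbon relative to it (4R).

Step 10
Reactants: 14 6-[(3S,4R)-4-ethenyl-4,7-dimethylocta-1,7-dien-3-yl]-7-methoxy-2H-chromen-2-one; 5 7-methoxy-6-vinyl-2H-chromen-2-one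
Product: 16 7-methoxy-6-[(E)-2-[(1R,2S)-2-(7-methoxy-2-oxo-2H-chromen-6-yl)-1,4-dimethylcyclohex-3-en-1-yl]ethenyl]-2H-chromen-2-one (the target), via vinylcyclohexene 15 (not isolated)
Conditions: Hoveyda–Grubbs II (5 mol %), 1,4-benzoquinone (10 mol %), toluene (0.01 M), 50 °C, Ar sparge; then 5 (3 equiv), Hoveyda–Grubbs II (5 mol %), concentrate to ca. 0.1 M, 80 °C
Reagents that add atoms: none
Why: Both events are Chauvin olefin metatheses ([2+2] to a ruthenacyclobutane, then cycloreversion); the closest known reaction types are ring-closing metathesis of 1,7-dienes onto 1,1-disubstituted alkenes to give trisubstituted cyclohexenes and cross metathesis of vinyl groups on quaternary carbons with styrenes. The alkylidene should load on the vinyl group at C6, the only monosubstituted alkene that is not neopentyl, and close the six-membered ring by ring-closing metathesis onto the isopropenyl carbon C4 (octa-1,7-diene unit, C4=C5 formed, ethylene lost). No stereocentre is created: C1 and C6 pass through unchanged, and the only new stereo-element, the C7=C8 geometry, should be E because aryl and the quaternary carbon lie trans in the metallacyclobutane and the process is reversible. The selectivity needed is six- over five-membered ring closure; the fully substituted C1 secures it by shielding its own vinyl group from initiation, and adding the vinylcoumarin only after ring closure keeps the C6 vinyl group from being capped. The neopentyl vinyl group that remains cannot homodimerise, so the excess styrene-type partner, whose homodimer can re-enter the cycle, should channel it into the cross product. Benzoquinone is added to suppress ruthenium hydride migration of the C6 vinyl double bond, which would erase the C6 stereocentre.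

**Compound list**

1 | 2-hydroxy-4-methoxybenzaldehyde | COc1ccc(C=O)c(O)c1 | starting material
2 | 5-bromo-2-hydroxy-4-methoxybenzaldehyde | COc1cc(O)c(C=O)cc1Br | intermediate
3 | ethyl (2E)-3-(5-bromo-2-hydroxy-4-methoxyphenyl)prop-2-enoate | CCOC(=O)/C=C/c1cc(Br)c(OC)cc1O | intermediate
4 | 6-bromo-7-methoxy-2H-chromen-2-one | COc1cc2oc(=O)ccc2cc1Br | intermediate
5 | 7-methoxy-6-vinyl-2H-chromen-2-one | COc1cc2oc(=O)ccc2cc1C=C | intermediate
6 | 6-[(E)-3-chloroprop-1-en-1-yl]-7-methoxy-2H-chromen-2-one | COc1cc2oc(=O)ccc2cc1/C=C/CCl | intermediate
7 | 5-methylhex-5-en-2-one | CC(=O)CCC(C)=C | starting material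
8 | diethyl 5-methylhexa-1,5-dien-2-yl phosphate | C=C(C)CCC(=C)OP(=O)(OCC)OCC | intermediate
9 | (5-methylhex-5-en-1-yn-1-yl)lithium | [Li]C#CCCC(C)=C | intermediate
10 | 6-methylhept-6-en-2-yn-1-ol | OCC#CCCC(C)=C | intermediate
11 | (2Z)-3,6-dimethylhepta-2,6-dien-1-ol | C=C(C)CC/C(C)=C\CO | intermediate
12 | (2Z)-1-chloro-3,6-dimethylhepta-2,6-diene | C=C(C)CC/C(C)=C\CCl | intermediate
13 | 2-[(2Z)-3,6-dimethylhepta-2,6-dien-1-yl]-4,4,5,5-tetramethyl-1,3,2-dioxaborolane | C=C(C)CC/C(C)=C\CB1OC(C)(C)C(C)(C)O1 | intermediate
14 | 6-[(3S,4R)-4-ethenyl-4,7-dimethylocta-1,7-dien-3-yl]-7-methoxy-2H-chromen-2-one | C=C[C@@]([C@H](C=C)c1cc2ccc(=O)oc2cc1OC)(C)CCC(C)=C | intermediate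
15 | 6-[(1S,6R)-6-ethenyl-3,6-dimethylcyclohex-2-en-1-yl]-7-methoxy-2H-chromen-2-one | C=C[C@@]1(C)CCC(C)=C[C@@H]1c1cc2ccc(=O)oc2cc1OC | intermediate
16 | 7-methoxy-6-[(E)-2-[(1R,2S)-2-(7-methoxy-2-oxo-2H-chromen-6-yl)-1,4-dimethylcyclohex-3-en-1-yl]ethenyl]-2H-chromen-2-one | COc1cc2oc(=O)ccc2cc1/C=C/[C@@]1(C)CCC(C)=C[C@@H]1c1cc2ccc(=O)oc2cc1OC | target

**Count**

Total step count: 10.
Longest linear sequence: 6 steps (steps 1, 2, 3, 4, 9, 10; the boronate branch, steps 5, 6, 7, 8, 9, 10, is equally long).

**Steps most likely to fail, with fallbacks**

First, step 10. After ring closure the cross metathesis at the neopentyl vinyl group may stall while the vinylcoumarin is drained into its own homodimer. The fallback keeps the ring-closing half and replaces the cross metathesis by an arylation. The first stage of step 10 would be run without vinylcoumarin, and 15 isolated. A Mizoroki–Heck reaction of 15 with bromocoumarin 4 (Pd(OAc)2, P(o-tol)3, Et3N, DMF, 100 °C) should then attach the aryl group to the terminal alkene carbon. The quaternary carbon offers no β-hydrogen, so elimination can only give the E-styryl alkene, and the trisubstituted ring alkene should not react. The fallback sets out from 15 and 4 and comes back to the route at 16; no new compound arises (F0).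

Second, step 9. The relative configuration at the new bond may come out opposite to the chair-model prediction. If so, the boronate of the other geometry is made by a different carbometalation logic and used in the same coupling. The fallback sets out from alkynol 10. trans-Hydroalumination with Red-Al in THF and iodination at −78 °C should give (2Z)-3-iodo-6-methylhepta-2,6-dien-1-ol F1. Me2CuLi should replace iodine by methyl with retention and give (2E)-3,6-dimethylhepta-2,6-dien-1-ol F2. NCS/Me2S should give (2E)-1-chloro-3,6-dimethylhepta-2,6-diene F3, and Pd2(dba)3/B2pin2 should give 2-[(2E)-3,6-dimethylhepta-2,6-dien-1-yl]-4,4,5,5-tetramethyl-1,3,2-dioxaborolane F4. Coupling of F4 with 6 under the conditions of step 9 comes back to the route at 14.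

Third, step 6. The iron-catalysed methylmagnesiation may be incomplete or may lose its syn selectivity through competing reduction of the alkyne. The fallback sets the Z-alkene by cuprate syn-addition to an alkynoate instead. It sets out from ketone 7: the sequence of step 5 is repeated through 8 and 9, but acetylide 9 is quenched with methyl chloroformate to give methyl 6-methylhept-6-en-2-ynoate F5. Me2CuLi in THF at −78 °C with a cold quench should add methyl and hydrogen to the same side and give methyl (2Z)-3,6-dimethylhepta-2,6-dienoate F6. DIBAL-H in CH2Cl2 at −78 °C should reduce the ester to the allylic alcohol, and the fallback comes back to the route at 11.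

**Further compounds**

F0 | step 10 | none | none
F1 | step 9 | (2Z)-3-iodo-6-methylhepta-2,6-dien-1-ol | C=C(C)CC/C(I)=C/CO
F2 | step 9 | (2E)-3,6-dimethylhepta-2,6-dien-1-ol | C=C(C)CC/C(C)=C/CO
F3 | step 9 | (2E)-1-chloro-3,6-dimethylhepta-2,6-diene | C=C(C)CC/C(C)=C/CCl
F4 | step 9 | 2-[(2E)-3,6-dimethylhepta-2,6-dien-1-yl]-4,4,5,5-tetramethyl-1,3,2-dioxaborolane | C=C(C)CC/C(C)=C/CB1OC(C)(C)C(C)(C)O1
F5 | step 6 | methyl 6-methylhept-6-en-2-ynoate | C=C(C)CCC#CC(=O)OC
F6 | step 6 | methyl (2Z)-3,6-dimethylhepta-2,6-dienoate | C=C(C)CC/C(C)=C\C(=O)OC
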